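**Retrosynthetic overview**

1. The C3–O acyl bond is cut last (Steglich esterification with (9Z)-hexadec-9-enoic acid), then the C7=C8 alkene (Wittig of a C10 ring phosphonium salt with purchased C30 all-trans-β-apo-8'-carotenal, which brings the unsubstituted β-ring ready-made).
2. The hydroxylated ring C1–C6 is the only ring the route closes and so the last ring of the skeleton to form. Its C3–C4 bond is made by a catalytic enantioselective chloro-Prins (carbonyl–diene) cyclisation of the achiral, acyclic dienal 9, which sets C3 (R), the tetrasubstituted C5=C6 alkene and a C7–Cl handle in one operation.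
3. Enabling feature: the C3 carbinol is homoallylic to the ring alkene C5=C6, whose other allylic position is the exocyclic C7. The unit C3–C4/C5=C6/C7–X is therefore the 1,4-adduct of an aldehyde carbon and a nucleophile across the 2,3-disubstituted diene C4=C5–C6=C7. Internal capture by the C3 oxygen at C7 would need a bridgehead alkene at C6, so the allyl cation must take an external nucleophile.
4. The quaternary C1 (gem-dimethyl) β to the aldehyde is a Claisen retron: dienal 9 comes from dienyl alcohol 6, made by Suzuki coupling and reduction from ethyl 3-methylbut-2-enoate.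

Key step: step 5

Remark: ring atoms are named by carotenoid numbering (C1 = CMe2, C2 = CH2, C3 = carbinol carbon, C4 = CH2, C5 = methyl-bearing alkene carbon, C6 = alkene carbon carrying the chain, C7 = first chain carbon). Compounds 4, 7, 12 (as the all-E isomer) and 16 are assumed to be purchased.

**Route**

Step 1
Reactants: 1 ethyl 3-methylbut-2-enoate
Product: 3 ethyl 2-bromo-3-methylbut-2-enoate, via dibromo ester 2 (not isolated)
Conditions: Br2, CH2Cl2, 0 °C; then Et3N, 0 °C → rt
Reagents that add atoms: bromine, BrBr
Why: Alkene bromination followed by base-induced dehydrobromination through the acidic α-hydrogen (E2/E1cB) should give the α-bromo enoate, a standard bromination–elimination sequence.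

Step 2
Reactants: 3 ethyl 2-bromo-3-methylbut-2-enoate; 4 isopropenylboronic acid pinacol ester
Product: 5 ethyl 3-methyl-2-(propan-2-ylidene)but-3-enoate
Conditions: Pd(OAc)2 (cat.), SPhos (cat.), K3PO4, toluene/H2O, 80 °C
Reagents that add atoms: none
Why: Suzuki–Miyaura coupling of an activated α-bromo enoate with an alkenylboronate under hindered-substrate ligand conditions should give the cross-conjugated dienoate, and no alkene geometry is at stake because the bromo alkene carries two identical methyl groups.

Step 3
Reactants: 5 ethyl 3-methyl-2-(propan-2-ylidene)but-3-enoate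
Product: 6 3-methyl-2-(propan-2-ylidene)but-3-en-1-ol
Conditions: DIBAL-H (2.2 equiv), CH2Cl2, −78 → 0 °C; Rochelle salt work-up
Reagents that add atoms: none
Why: DIBAL-H 1,2-reduction of an α,β-unsaturated ester should give the allylic alcohol without touching the diene.

Step 4
Reactants: 6 3-methyl-2-(propan-2-ylidene)but-3-en-1-ol; 7 butyl vinyl ether
Product: 9 3,3,5-trimethyl-4-methylidenehex-5-enal, via allyl vinyl ether 8 (not isolated)
Conditions: Pd(TFA)2 (cat.), 4,7-diphenyl-1,10-phenanthroline (cat.), Et3N (cat.), butyl vinyl ether (excess), 75 °C; evaporate; then toluene, BHT (trace), 140 °C, sealed tube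
Reagents that add atoms: none
Why: Pd(II)-catalysed transfer vinylation followed by an aliphatic Claisen [3,3]-rearrangement should create the quaternary C1 with both methyl groups and transpose the alkene into the 2,3-disubstituted diene, with no stereocentre formed.

Step 5
Reactants: 9 3,3,5-trimethyl-4-methylidenehex-5-enal
Product: 10 (1R)-4-(chloromethyl)-3,5,5-trimethylcyclohex-3-en-1-ol
Conditions: HCl (1.5 equiv, ethereal), chiral arylpyrrolidine–tert-leucine thiourea hydrogen-bond donor (10 mol %, enantiomer selected for Re-face attack), TBME/toluene, −60 → −40 °C; cold NaHCO3 quench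
Reagents that add atoms: hydrogen chloride, Cl
Why: Proposed new method: the HCl–chiral hydrogen-bond-donor complex activates the aldehyde of 9, the terminal diene carbon C4 attacks C3 through a chair-like transition state to give a ring-bound tertiary allyl cation (C5–C6–C7) paired with the catalyst-bound chloride, and the ion pair collapses at the primary terminus C7, a net 1,4-hydroxy-chlorination of the diene; the closest known reaction type is the enantioselective Prins (carbonyl–ene type) cyclisation of alkenyl aldehydes under chiral hydrogen-bond-donor/HCl co-catalysis, extended here to a diene terminator with chloride capture. The ring closes in the type-II mode, 6-endo-trig with respect to the attacking C4=C5 bond and exo with respect to the carbonyl, helped by the gem-dimethyl group (Thorpe–Ingold effect). The single new stereocentre C3 is set by the catalyst, which must deliver C4 to the Re face of the aldehyde to give (R); the substrate is achiral, so this is the only stereo-determining event. Regioselectivity for C7–Cl with the tetrasubstituted C5=C6 alkene is expected because the primary allylic chloride is the thermodynamic product and a tertiary C5 chloride would re-ionise under the acidic conditions, while closure at C7 would be a 5-endo process and oxygen capture at C7 would give a bridgehead alkene, so the substrate excludes both. Chemoselectivity over proton loss to ene-type dienes and over direct HCl addition to the diene is expected from the low temperature, the non-basic medium and the catalyst-accelerated intramolecular pathway.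

Step 6
Reactants: 10 (1R)-4-(chloromethyl)-3,5,5-trimethylcyclohex-3-en-1-ol
Product: 11 {[(4R)-4-hydroxy-2,6,6-trimethylcyclohex-1-en-1-yl]methyl}triphenylphosphonium chloride
Conditions: PPh3 (1.1 equiv), MeCN, 70 °C
Reagents that add atoms: triphenylphosphine, c1ccc(cc1)P(c1ccccc1)c1ccccc1
Why: SN2 quaternisation of the primary allylic chloride by triphenylphosphine should give the C10 Wittig salt, since the SN2' position C5 is fully substituted and the free hydroxyl is inert.

Step 7
Reactants: 11 {[(4R)-4-hydroxy-2,6,6-trimethylcyclohex-1-en-1-yl]methyl}triphenylphosphonium chloride; 12 all-trans-β-apo-8'-carotenal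
Product: 15 (3R)-β-cryptoxanthin, via phosphonium ylide 13 (not isolated), via 7Z isomer 14 (not isolated)
Conditions: NaOMe (1.2 equiv), CH2Cl2/MeOH, 0 °C → rt, Ar, dark; then n-heptane, reflux (Z → E)
Reagents that add atoms: none
Why: Wittig olefination of the semi-stabilised allylic ylide with the polyene aldehyde should form the C7=C8 bond without protecting the hydroxyl, and the sterically strained 7Z portion is expected to relax thermally to the all-E polyene, the usual practice in carotenoid Wittig couplings.

Step 8
Reactants: 15 (3R)-β-cryptoxanthin; 16 (9Z)-hexadec-9-enoic acid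
Product: 17 (3R)-β,β-caroten-3-yl (9Z)-hexadec-9-enoate
Conditions: DCC (1.2 equiv), DMAP (cat.), CH2Cl2, 0 °C → rt, Ar, dark
Reagents that add atoms: none
Why: Steglich esterification acylates the secondary hydroxyl with retention at C3 (the C3–O bond is not broken) and should leave the polyene and the isolated Z-alkene of the acid untouched.

**Compound list**

1 | ethyl 3-methylbut-2-enoate | CCOC(=O)C=C(C)C | starting material
2 | ethyl 2,3-dibromo-3-methylbutanoate (racemic) | CCOC(=O)C(Br)C(C)(C)Br | intermediate
3 | ethyl 2-bromo-3-methylbut-2-enoate | CCOC(=O)C(Br)=C(C)C | intermediate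
4 | 4,4,5,5-tetramethyl-2-(prop-1-en-2-yl)-1,3,2-dioxaborolane (isopropenylboronic acid pinacol ester) | CC(=C)B1OC(C)(C)C(C)(C)O1 | starting material
5 | ethyl 3-methyl-2-(propan-2-ylidene)but-3-enoate | CCOC(=O)C(C(C)=C)=C(C)C | intermediate
6 | 3-methyl-2-(propan-2-ylidene)but-3-en-1-ol | OCC(C(C)=C)=C(C)C | intermediate
7 | butyl vinyl ether | C=COCCCC | starting material
8 | 3-[(ethenyloxy)methyl]-2,4-dimethylpenta-1,3-diene | C=COCC(C(C)=C)=C(C)C | intermediate
9 | 3,3,5-trimethyl-4-methylidenehex-5-enal | O=CCC(C)(C)C(=C)C(C)=C | intermediate
10 | (1R)-4-(chloromethyl)-3,5,5-trimethylcyclohex-3-en-1-ol | O[C@@H]1CC(C)=C(CCl)C(C)(C)C1 | intermediate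
11 | {[(4R)-4-hydroxy-2,6,6-trimethylcyclohex-1-en-1-yl]methyl}triphenylphosphonium chloride | O[C@@H]1CC(C)=C(C[P+](c2ccccc2)(c2ccccc2)c2ccccc2)C(C)(C)C1.[Cl-] | intermediate
12 | all-trans-8'-apo-β-caroten-8'-al (β-apo-8'-carotenal, C30) | O=C/C(C)=C/C=C/C(C)=C/C=C/C=C(C)/C=C/C=C(C)/C=C/C1=C(C)CCCC1(C)C | starting material
13 | {[(4R)-4-hydroxy-2,6,6-trimethylcyclohex-1-en-1-yl]methylidene}triphenylphosphorane | O[C@@H]1CC(C)=C(C=P(c2ccccc2)(c2ccccc2)c2ccccc2)C(C)(C)C1 | intermediate
14 | (3R,7Z)-β,β-caroten-3-ol (7Z portion of the Wittig product) | O[C@@H]1CC(C)=C(\C=C/C(C)=C/C=C/C(C)=C/C=C/C=C(C)/C=C/C=C(C)/C=C/C2=C(C)CCCC2(C)C)C(C)(C)C1 | intermediate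
15 | (3R)-β,β-caroten-3-ol ((3R)-β-cryptoxanthin, all-E) | O[C@@H]1CC(C)=C(/C=C/C(C)=C/C=C/C(C)=C/C=C/C=C(C)/C=C/C=C(C)/C=C/C2=C(C)CCCC2(C)C)C(C)(C)C1 | intermediate
16 | (9Z)-hexadec-9-enoic acid (palmitoleic acid) | CCCCCC/C=C\CCCCCCCC(=O)O | starting material
17 | (3R)-β,β-caroten-3-yl (9Z)-hexadec-9-enoate | CCCCCC/C=C\CCCCCCCC(=O)O[C@@H]1CC(C)=C(/C=C/C(C)=C/C=C/C(C)=C/C=C/C=C(C)/C=C/C=C(C)/C=C/C2=C(C)CCCC2(C)C)C(C)(C)C1 | target

**Totals**

Total step count: 8. Longest linear sequence: 8 steps (1 → 17); all other building blocks are purchased.

**Steps most likely to fail**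

Step 5 (proposed new method). The aldehyde faces may be poorly discriminated. The allyl cation may lose a proton to ene-type dienes, or HCl may add directly to the diene before cyclisation. Fallback with known chemistry, setting out from 9: the stoichiometric Lewis-acid halo-Prins cyclisation (TiCl4, CH2Cl2, −78 °C) should give racemic 4-(chloromethyl)-3,5,5-trimethylcyclohex-3-en-1-ol F1. A lipase-catalysed kinetic resolution (immobilised Burkholderia cepacia lipase, vinyl acetate, MTBE, rt) is then expected to acylate the R enantiomer, as the empirical rule for secondary alcohols predicts with the CMe2-flanked side as the large group. This gives (1R)-4-(chloromethyl)-3,5,5-trimethylcyclohex-3-en-1-yl acetate F2 and leaves (1S)-4-(chloromethyl)-3,5,5-trimethylcyclohex-3-en-1-ol F3, which is separated by chromatography. Reductive removal of the acetyl group from F2 (DIBAL-H, CH2Cl2, −78 °C, which spares the allylic chloride) comes back to the route at 10.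

Step 7. The hindered C10 ylide may add slowly to the α-methyl polyene aldehyde, and the 7Z to E isomerisation may be incomplete or accompanied by polyene degradation. Fallback setting out from 10: displacement with sodium 1,3-benzothiazole-2-thiolate (DMF, rt) should give 2-({[(4R)-4-hydroxy-2,6,6-trimethylcyclohex-1-en-1-yl]methyl}sulfanyl)-1,3-benzothiazole F4. Chemoselective sulfur oxidation (H2O2, cat. ammonium molybdate, EtOH, 0 °C → rt) should give 2-({[(4R)-4-hydroxy-2,6,6-trimethylcyclohex-1-en-1-yl]methyl}sulfonyl)-1,3-benzothiazole F5. Julia–Kocienski olefination of F5 with 12 (NaHMDS, 2.1 equiv, THF, −78 °C → rt), followed by the same thermal isomerisation, comes back to the route at 15 and bypasses the phosphonium salt 11.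

Step 4. The dienal may cyclise prematurely and without stereocontrol by a thermal carbonyl–ene reaction, or the diene may oligomerise at the temperature of the rearrangement. Fallback setting out from 6: a Johnson–Claisen rearrangement (triethyl orthoacetate, cat. propionic acid, 140 °C, ethanol distilled off) should give ethyl 3,3,5-trimethyl-4-methylidenehex-5-enoate F6, which cannot cyclise. Partial reduction of F6 (DIBAL-H, 1.0 equiv, toluene, −78 °C) releases the aldehyde only in the cold and comes back to the route at 9.

**Further compounds**

F1 | step 5 | rac-4-(chloromethyl)-3,5,5-trimethylcyclohex-3-en-1-ol | OC1CC(C)=C(CCl)C(C)(C)C1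
F2 | step 5 | (1R)-4-(chloromethyl)-3,5,5-trimethylcyclohex-3-en-1-yl acetate | CC(=O)O[C@@H]1CC(C)=C(CCl)C(C)(C)C1
F3 | step 5 | (1S)-4-(chloromethyl)-3,5,5-trimethylcyclohex-3-en-1-ol | O[C@H]1CC(C)=C(CCl)C(C)(C)C1
F4 | step 7 | 2-({[(4R)-4-hydroxy-2,6,6-trimethylcyclohex-1-en-1-yl]methyl}sulfanyl)-1,3-benzothiazole | O[C@@H]1CC(C)=C(CSc2nc3ccccc3s2)C(C)(C)C1
F5 | step 7 | 2-({[(4R)-4-hydroxy-2,6,6-trimethylcyclohex-1-en-1-yl]methyl}sulfonyl)-1,3-benzothiazole | O[C@@H]1CC(C)=C(CS(=O)(=O)c2nc3ccccc3s2)C(C)(C)C1
F6 | step 4 | ethyl 3,3,5-trimethyl-4-methylidenehex-5-enoate | CCOC(=O)CC(C)(C)C(=C)C(C)=C
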